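**Plan**
Numbering: C1 is the carboxyl carbon, C3 and C6 are the ring carbons bound to O2 and O1, C7–C14 is the side chain and C14 carries the phenyl group.
Structural feature: C1–C6, with methyls on C4 and C6 and oxygen on C3, are the six carbons of a 4,6-dimethylcyclohex-3-en-1-ol; its ring alkene is the C1–C6 bond that the target lacks.
Retrosynthetic cuts, in order: ester hydrolysis; C8–H with C9=C10 (allylic diazene shift, back to a C10 carbinol and enone); C6–C7 (ring peroxycarbenium ion plus a C7–C14 silyl dienol ether); O2–C3 and O1–C6 with C1 and C6 rejoined as the carbocycle alkene; C10–C11 of the side chain by Claisen rearrangement.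
Forward: Birch-derived cyclohexenol, resolved cis mesylate, then one operation (ozonolysis, acetalisation, peroxide alkylation) builds the 1,2-dioxane, the only ring formed; acetal to ester; chain joined at C6; C10 reduced; alkene transposed; ester saponified.
Stereochemistry: C4 from lipase resolution of the cis alcohol; C3 by SN2 inversion; C6 by axial attack on the ring peroxycarbenium ion; C12 by Sharpless kinetic resolution and Johnson–Claisen 1,3-transfer; C10 (temporary) by CBS reduction; C8 and the E C9=C10 alkene by the suprafacial diazene hydrogen shift; E C13=C14 from the Claisen chair.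

Key step: step 6

Assumption: the lipase follows Kazlauskas' rule and acylates the (1R)-carbinol of the cis alcohol; the sense would be confirmed on 7 (Mosher ester) before material is committed.

**Step 1**
Reactants: 1 2,4-dimethylanisole
Product: 3 4,6-dimethylcyclohex-3-en-1-one (racemic), via Birch diene 2 (not isolated)
Conditions: Li, NH3 (l), t-BuOH, THF, −78 → −33 °C; then (CO2H)2 (cat.), MeOH/H2O, 23 °C
Reagents that add atoms: water, O
Why: Birch reduction leaves the methoxy and both methyl groups on sp2 carbons, and mild enol ether hydrolysis then gives the β,γ-unsaturated ketone without moving the trisubstituted alkene into conjugation, the methyl-bearing α-carbon being formed racemic.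

**Step 2**
Reactants: 3 4,6-dimethylcyclohex-3-en-1-one (racemic)
Product: 4 cis-4,6-dimethylcyclohex-3-en-1-ol (racemic)
Conditions: LiBH(s-Bu)3 (L-Selectride), THF, −78 °C; then NaOH, H2O2, 0 °C
Reagents that add atoms: none
Why: Hindered trialkylborohydride reduction of a 2-alkylcyclohexanone delivers hydride from the equatorial side, so the hydroxyl should end up axial and cis to the adjacent methyl.

**Step 3**
Reactants: 4 cis-4,6-dimethylcyclohex-3-en-1-ol (racemic); 5 vinyl acetate
Product: 6 (1R,6S)-4,6-dimethylcyclohex-3-en-1-yl acetate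
Conditions: immobilised Candida antarctica lipase B (Novozym 435), vinyl acetate, MTBE, 30 °C, stopped below half conversion
Reagents that add atoms: vinyl acetate, C=COC(C)=O
Why: Lipase kinetic resolution by irreversible transesterification should acylate the (1R)-carbinol, whose larger flank is the methyl-bearing carbon (Kazlauskas' rule), and leave the (1S,6R)-alcohol.

**Step 4**
Reactants: 6 (1R,6S)-4,6-dimethylcyclohex-3-en-1-yl acetate
Product: 7 (1R,6S)-4,6-dimethylcyclohex-3-en-1-ol
Conditions: K2CO3 (cat.), MeOH, 23 °C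
Reagents that add atoms: none
Why: Base-catalysed transesterification to methyl acetate frees the alcohol without touching either stereocentre or the alkene.

**Step 5**
Reactants: 7 (1R,6S)-4,6-dimethylcyclohex-3-en-1-ol; 8 methanesulfonyl chloride
Product: 9 (1R,6S)-4,6-dimethylcyclohex-3-en-1-yl methanesulfonate
Conditions: MsCl, Et3N, CH2Cl2, 0 °C
Reagents that add atoms: methanesulfonyl chloride, CS(=O)(=O)Cl
Why: O-sulfonylation of the secondary alcohol (via sulfene) proceeds with retention, which places the leaving group cis to the future C4 methyl.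

**Step 6**
Reactants: 9 (1R,6S)-4,6-dimethylcyclohex-3-en-1-yl methanesulfonate
Product: 12 (3S,4S)-3-(2,2-dimethoxyethyl)-6-methoxy-4,6-dimethyl-1,2-dioxane (C6 epimers), via hydroperoxy ketal aldehyde 10 (not isolated), via hydroperoxy ketal acetal 11 (not isolated)
Conditions: O3, CH2Cl2/MeOH (4:1), −78 °C, N2 purge; p-TsOH·H2O (cat.), −78 → 23 °C; NaHCO3, solvent exchange to THF below 20 °C; KOtBu, 18-crown-6, 0 °C
Reagents that add atoms: ozone, [O-][O+]=O; methanol, CO
Why: Ozone adds to the only C=C, the primary ozonide should fragment so that the ketone oxide sits on the more substituted C6, methanol traps it as the hydroperoxy ketal, and acid then turns the C1 aldehyde into its dimethyl acetal so that E1cB loss of the mesylate is blocked. Potassium tert-butoxide deprotonates the hydroperoxide, which displaces the C3 mesylate in a 6-exo-tet SN2 closure of the 1,2-dioxane (C6–O1 from the ozonolysis, C3–O2 from the alkylation). The closest known reactions are Criegee ozonolysis of trisubstituted alkenes in methanol with Schreiber-type in situ acetalisation, and intramolecular alkylation of hydroperoxy ketals by secondary sulfonates. C3 is set by inversion of the resolved cis carbinol, which converts the cis sulfonate/methyl pair into the 3,4-cis dioxane; C4 is carried through and the C6 ketal centre is left as a mixture because it is replaced in step 14. The step needs the right direction of ozonide cleavage, secured by the greater substitution at C6 and the inductive pull of the homoallylic sulfonate on C1, and substitution rather than elimination at C3, favoured by the weakly basic but strongly nucleophilic peroxide anion, the six-membered transition state and the masked aldehyde.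

**Step 7**
Reactants: 12 (3S,4S)-3-(2,2-dimethoxyethyl)-6-methoxy-4,6-dimethyl-1,2-dioxane (C6 epimers)
Product: 13 methyl 2-[(3S,4S)-6-methoxy-4,6-dimethyl-1,2-dioxan-3-yl]acetate (C6 epimers)
Conditions: O3, EtOAc, −78 → 0 °C; N2 purge
Reagents that add atoms: ozone, [O-][O+]=O
Why: Deslongchamps oxidation of an acetal by ozone inserts into the acetal C–H bond, activated by two antiperiplanar oxygen lone pairs, and the hydrotrioxide collapses to the methyl ester, while the peroxyketal carbon has no hydrogen and should be inert.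

**Step 8**
Reactants: 14 (E)-1-phenylbut-2-en-1-one
Product: 15 (E)-1-phenylbut-2-en-1-ol (racemic)
Conditions: NaBH4, CeCl3·7H2O, MeOH, 0 °C
Reagents that add atoms: none
Why: Luche reduction gives clean 1,2-reduction of the aryl enone.

**Step 9**
Reactants: 15 (E)-1-phenylbut-2-en-1-ol (racemic)
Product: 16 (1R,2E)-1-phenylbut-2-en-1-ol
Conditions: Ti(OiPr)4 (cat.), D-(−)-diisopropyl tartrate, t-BuOOH (0.6 equiv), 4 Å MS, CH2Cl2, −20 °C
Reagents that add atoms: none
Why: Sharpless kinetic resolution of a secondary E-allylic alcohol: with the D-tartrate the (S)-enantiomer should be epoxidised fast and the (R)-alcohol recovered.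

**Step 10**
Reactants: 16 (1R,2E)-1-phenylbut-2-en-1-ol; 17 triethyl orthoacetate
Product: 19 ethyl (3S,4E)-3-methyl-5-phenylpent-4-enoate, via ketene acetal 18 (not isolated)
Conditions: CH3C(OEt)3, EtCO2H (cat.), 135 °C, EtOH distilled off
Reagents that add atoms: triethyl orthoacetate, CCOC(C)(OCC)OCC
Why: Johnson–Claisen rearrangement through a chair with phenyl equatorial should transfer the carbinol chirality suprafacially to the new C12 centre (3S in 19) and give the E styrene.

**Step 11**
Reactants: 19 ethyl (3S,4E)-3-methyl-5-phenylpent-4-enoate; 20 N,O-dimethylhydroxylamine hydrochloride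
Product: 21 (3S,4E)-N-methoxy-N,3-dimethyl-5-phenylpent-4-enamide
Conditions: MeNHOMe·HCl, i-PrMgCl, THF, −20 → 0 °C
Reagents that add atoms: N,O-dimethylhydroxylamine hydrochloride, CNOC.Cl
Why: Aminolysis of the ester by the magnesium amide of the hydroxylamine gives the Weinreb amide directly, and the β-stereocentre is not acidic.

**Step 12**
Reactants: 21 (3S,4E)-N-methoxy-N,3-dimethyl-5-phenylpent-4-enamide; 22 2-methylallylmagnesium chloride
Product: 23 (6S,7E)-2,6-dimethyl-8-phenylocta-1,7-dien-4-one
Conditions: 2-methylallylmagnesium chloride, THF, −78 → 0 °C; aq. NH4Cl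
Reagents that add atoms: 2-methylallylmagnesium chloride, CC(=C)C[Mg]Cl
Why: Grignard addition to a Weinreb amide stops at the chelated tetrahedral adduct, so the β,γ-unsaturated ketone should be released only on cold, buffered work-up.

**Step 13**
Reactants: 23 (6S,7E)-2,6-dimethyl-8-phenylocta-1,7-dien-4-one; 24 tert-butyldimethylsilyl trifluoromethanesulfonate
Product: 25 tert-butyl{[(3Z,6S,7E)-2,6-dimethyl-8-phenylocta-1,3,7-trien-4-yl]oxy}dimethylsilane
Conditions: TBSOTf, Et3N, CH2Cl2, 0 °C
Reagents that add atoms: tert-butyldimethylsilyl trifluoromethanesulfonate, CC(C)(C)[Si](C)(C)OS(=O)(=O)C(F)(F)F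
Why: Soft enolisation removes the doubly activated proton between carbonyl and alkene (C9), so O-silylation should give the conjugated 2-silyloxy diene and not the enol ether toward C11; the enol ether geometry has no consequence.

**Step 14**
Reactants: 13 methyl 2-[(3S,4S)-6-methoxy-4,6-dimethyl-1,2-dioxan-3-yl]acetate (C6 epimers); 25 tert-butyl{[(3Z,6S,7E)-2,6-dimethyl-8-phenylocta-1,3,7-trien-4-yl]oxy}dimethylsilane
Product: 26 methyl 2-[(3S,4S,6R)-6-[(2E,6S,7E)-2,6-dimethyl-4-oxo-8-phenylocta-2,7-dien-1-yl]-4,6-dimethyl-1,2-dioxan-3-yl]acetate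
Conditions: TiCl4, CH2Cl2, −78 °C
Reagents that add atoms: none
Why: Vinylogous Mukaiyama-type substitution: TiCl4 ionises either ketal epimer to the same ring peroxycarbenium ion, the dienol ether attacks through its unhindered terminal carbon (C7), and axial attack on the half-chair with the C4 methyl pseudoequatorial should place the chain trans to the C4 methyl and the C3 arm, the enone forming mainly as the more stable E isomer (any Z isomer removed by chromatography).

**Step 15**
Reactants: 26 methyl 2-[(3S,4S,6R)-6-[(2E,6S,7E)-2,6-dimethyl-4-oxo-8-phenylocta-2,7-dien-1-yl]-4,6-dimethyl-1,2-dioxan-3-yl]acetate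
Product: 27 methyl 2-[(3S,4S,6R)-6-[(2E,4S,6S,7E)-4-hydroxy-2,6-dimethyl-8-phenylocta-2,7-dien-1-yl]-4,6-dimethyl-1,2-dioxan-3-yl]acetate
Conditions: (R)-2-methyl-CBS-oxazaborolidine, catecholborane, toluene, −78 °C
Reagents that add atoms: none
Why: Corey–Bakshi–Shibata reduction under catalyst control, with the trisubstituted alkenyl group as the large substituent, should give the 10S carbinol by 1,2-reduction, and neither the ester nor the dialkyl peroxide is reduced by catecholborane at this temperature.

**Step 16**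
Reactants: 27 methyl 2-[(3S,4S,6R)-6-[(2E,4S,6S,7E)-4-hydroxy-2,6-dimethyl-8-phenylocta-2,7-dien-1-yl]-4,6-dimethyl-1,2-dioxan-3-yl]acetate; 28 2-nitrobenzenesulfonohydrazide (NBSH)
Product: 31 methyl 2-[(3S,4S,6S)-6-[(2R,3E,6S,7E)-2,6-dimethyl-8-phenylocta-3,7-dien-1-yl]-4,6-dimethyl-1,2-dioxan-3-yl]acetate, via allylic sulfonylhydrazide 29 (not isolated), via allylic diazene 30 (not isolated)
Conditions: PPh3, DEAD, NBSH, N-methylmorpholine, −30 → 23 °C
Reagents that add atoms: none
Why: Myers reductive 1,3-transposition: Mitsunobu displacement inverts C10, sulfinic acid is lost on warming, and the diazene transfers hydrogen suprafacially to C8 with loss of N2 through the conformer in which C10–H eclipses the C8 methyl (least A1,3 strain), which should give 8R and the E C9=C10 alkene.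

**Step 17**
Reactants: 31 methyl 2-[(3S,4S,6S)-6-[(2R,3E,6S,7E)-2,6-dimethyl-8-phenylocta-3,7-dien-1-yl]-4,6-dimethyl-1,2-dioxan-3-yl]acetate
Product: 32 2-[(3S,4S,6S)-6-[(2R,3E,6S,7E)-2,6-dimethyl-8-phenylocta-3,7-dien-1-yl]-4,6-dimethyl-1,2-dioxan-3-yl]acetic acid (CNP0179089.3)
Conditions: LiOH, THF/H2O, 0 °C; then 1 M HCl
Reagents that add atoms: lithium hydroxide, [Li+].[OH-]
Why: Saponification of the methyl ester at low temperature should outpace base-induced opening of the β-peroxy ester, and no stereocentre is α to the carboxyl group.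

**Compound list**
1 | 2,4-dimethylanisole | COc1ccc(C)cc1C | starting material
2 | 1-methoxy-2,4-dimethylcyclohexa-1,4-diene | COC1=C(C)CC(C)=CC1 | intermediate (not isolated)
3 | 4,6-dimethylcyclohex-3-en-1-one (racemic) | CC1=CCC(=O)C(C)C1 | intermediate
4 | cis-4,6-dimethylcyclohex-3-en-1-ol (racemic; relative configuration shown) | CC1=CC[C@@H](O)[C@@H](C)C1 | intermediate
5 | vinyl acetate | C=COC(C)=O | starting material
6 | (1R,6S)-4,6-dimethylcyclohex-3-en-1-yl acetate | CC1=CC[C@@H](OC(C)=O)[C@@H](C)C1 | intermediate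
7 | (1R,6S)-4,6-dimethylcyclohex-3-en-1-ol | CC1=CC[C@@H](O)[C@@H](C)C1 | intermediate
8 | methanesulfonyl chloride | CS(=O)(=O)Cl | starting material
9 | (1R,6S)-4,6-dimethylcyclohex-3-en-1-yl methanesulfonate | CC1=CC[C@@H](OS(C)(=O)=O)[C@@H](C)C1 | intermediate
10 | (3R,4S)-6-hydroperoxy-6-methoxy-4-methyl-1-oxoheptan-3-yl methanesulfonate (C6 epimers) | O=CC[C@@H](OS(C)(=O)=O)[C@@H](C)CC(C)(OC)OO | intermediate (not isolated)
11 | (3R,4S)-6-hydroperoxy-1,1,6-trimethoxy-4-methylheptan-3-yl methanesulfonate (C6 epimers) | COC(OC)C[C@@H](OS(C)(=O)=O)[C@@H](C)CC(C)(OC)OO | intermediate (not isolated)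
12 | (3S,4S)-3-(2,2-dimethoxyethyl)-6-methoxy-4,6-dimethyl-1,2-dioxane (C6 epimers) | COC1(C)C[C@H](C)[C@H](CC(OC)OC)OO1 | intermediate
13 | methyl 2-[(3S,4S)-6-methoxy-4,6-dimethyl-1,2-dioxan-3-yl]acetate (C6 epimers) | COC1(C)C[C@H](C)[C@H](CC(=O)OC)OO1 | intermediate
14 | (E)-1-phenylbut-2-en-1-one | C/C=C/C(=O)c1ccccc1 | starting material
15 | (E)-1-phenylbut-2-en-1-ol (racemic) | C/C=C/C(O)c1ccccc1 | intermediate
16 | (1R,2E)-1-phenylbut-2-en-1-ol | C/C=C/[C@@H](O)c1ccccc1 | intermediate
17 | triethyl orthoacetate | CCOC(C)(OCC)OCC | starting material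
18 | {(1R,2E)-1-[(1-ethoxyethenyl)oxy]but-2-en-1-yl}benzene | C=C(OCC)O[C@H](/C=C/C)c1ccccc1 | intermediate (not isolated)
19 | ethyl (3S,4E)-3-methyl-5-phenylpent-4-enoate | CCOC(=O)C[C@H](C)/C=C/c1ccccc1 | intermediate
20 | N,O-dimethylhydroxylamine hydrochloride | CNOC.Cl | starting material
21 | (3S,4E)-N-methoxy-N,3-dimethyl-5-phenylpent-4-enamide | CON(C)C(=O)C[C@H](C)/C=C/c1ccccc1 | intermediate
22 | 2-methylallylmagnesium chloride | CC(=C)C[Mg]Cl | starting material
23 | (6S,7E)-2,6-dimethyl-8-phenylocta-1,7-dien-4-one | CC(=C)CC(=O)C[C@H](C)/C=C/c1ccccc1 | intermediate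
24 | tert-butyldimethylsilyl trifluoromethanesulfonate | CC(C)(C)[Si](C)(C)OS(=O)(=O)C(F)(F)F | starting material
25 | tert-butyl{[(3Z,6S,7E)-2,6-dimethyl-8-phenylocta-1,3,7-trien-4-yl]oxy}dimethylsilane | CC(=C)/C=C(\O[Si](C)(C)C(C)(C)C)C[C@H](C)/C=C/c1ccccc1 | intermediate
26 | methyl 2-[(3S,4S,6R)-6-[(2E,6S,7E)-2,6-dimethyl-4-oxo-8-phenylocta-2,7-dien-1-yl]-4,6-dimethyl-1,2-dioxan-3-yl]acetate | C[C@H](/C=C/c1ccccc1)CC(=O)/C=C(\C)C[C@@]1(C)C[C@H](C)[C@H](CC(=O)OC)OO1 | intermediate
27 | methyl 2-[(3S,4S,6R)-6-[(2E,4S,6S,7E)-4-hydroxy-2,6-dimethyl-8-phenylocta-2,7-dien-1-yl]-4,6-dimethyl-1,2-dioxan-3-yl]acetate | C[C@H](/C=C/c1ccccc1)C[C@H](O)/C=C(\C)C[C@@]1(C)C[C@H](C)[C@H](CC(=O)OC)OO1 | intermediate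
28 | 2-nitrobenzenesulfonohydrazide (NBSH) | NNS(=O)(=O)c1ccccc1[N+](=O)[O-] | starting material
29 | methyl 2-[(3S,4S,6R)-6-[(2E,4R,6S,7E)-2,6-dimethyl-4-[1-(2-nitrophenylsulfonyl)hydrazinyl]-8-phenylocta-2,7-dien-1-yl]-4,6-dimethyl-1,2-dioxan-3-yl]acetate | C[C@H](/C=C/c1ccccc1)C[C@@H](N(N)S(=O)(=O)c1ccccc1[N+](=O)[O-])/C=C(\C)C[C@@]1(C)C[C@H](C)[C@H](CC(=O)OC)OO1 | intermediate (not isolated)
30 | methyl 2-[(3S,4S,6R)-6-[(2E,4R,6S,7E)-4-diazenyl-2,6-dimethyl-8-phenylocta-2,7-dien-1-yl]-4,6-dimethyl-1,2-dioxan-3-yl]acetate | C[C@H](/C=C/c1ccccc1)C[C@@H](N=N)/C=C(\C)C[C@@]1(C)C[C@H](C)[C@H](CC(=O)OC)OO1 | intermediate (not isolated)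
31 | methyl 2-[(3S,4S,6S)-6-[(2R,3E,6S,7E)-2,6-dimethyl-8-phenylocta-3,7-dien-1-yl]-4,6-dimethyl-1,2-dioxan-3-yl]acetate (C6 descriptor changes from R to S by CIP priority only) | C[C@H](/C=C/c1ccccc1)C/C=C/[C@H](C)C[C@@]1(C)C[C@H](C)[C@H](CC(=O)OC)OO1 | intermediate
32 | 2-[(3S,4S,6S)-6-[(2R,3E,6S,7E)-2,6-dimethyl-8-phenylocta-3,7-dien-1-yl]-4,6-dimethyl-1,2-dioxan-3-yl]acetic acid | C[C@H](/C=C/c1ccccc1)C/C=C/[C@H](C)C[C@@]1(C)C[C@H](C)[C@H](CC(=O)O)OO1 | target

**Step count**
Total: 17 steps. Longest linear sequence: 11 steps (steps 1–7 and 14–17); the side-chain branch is steps 8–13.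

**Steps most likely to fail**

Step 6. Elimination of the mesylate (E2 toward C2 or C4, or E1cB if acetalisation is incomplete) or acid-promoted loss of the hydroperoxy group may outrun the 6-exo-tet alkylation. The fallback reverses the order of the two C–O bond formations. It sets out from mesylate 9. Intermolecular SN2 with the caesium salt of 2-methoxypropan-2-yl hydroperoxide (CsOH·H2O, DMF) would give, with inversion, the trans peroxide (4S,5S)-4-[(2-methoxypropan-2-yl)peroxy]-1,5-dimethylcyclohex-1-ene F1. Ozonolysis with dimethyl sulfide work-up, which leaves a dialkyl peroxide intact, would give (3S,4S)-3-[(2-methoxypropan-2-yl)peroxy]-4-methyl-6-oxoheptanal F2. p-TsOH in methanol would then unmask the C3 hydroperoxide, which closes onto the C6 ketone as the cyclic methoxy peroxyketal while the aldehyde becomes its dimethyl acetal. The fallback comes back to the route at 12.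

Step 14. The dienol ether may attack through C9 instead of C7, the peroxycarbenium ion may undergo a carbon-to-oxygen shift before it is captured, or the nucleophile may enter cis to the C4 methyl. The fallback delivers C7–C14 as an allylsilane, the nucleophile class best documented for peroxycarbenium ions. It sets out from 21 and 13. Weinreb amide 21 and the allylic Grignard reagent from 3-chloro-2-[(trimethylsilyl)methyl]prop-1-ene would give (6S,7E)-6-methyl-8-phenyl-2-[(trimethylsilyl)methyl]octa-1,7-dien-4-one F3. Hosomi–Sakurai reaction of this allylsilane with 13 (TiCl4, CH2Cl2, −78 °C) would give methyl 2-[(3S,4S,6R)-4,6-dimethyl-6-[(6S,7E)-6-methyl-2-methylidene-4-oxo-8-phenyloct-7-en-1-yl]-1,2-dioxan-3-yl]acetate F4. Brief treatment with DBU would move the exocyclic alkene into conjugation. The fallback comes back to the route at enone 26.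

Step 16. The phosphine may attack the O–O bond, or the activated allylic alcohol may ionise or react SN2′, so that C8 forms with poor fidelity. The fallback is a Tsuji–Mandai hydrogenolysis, which needs phosphine only as a ligand in catalytic amount. It sets out from alcohol 27, which would be formylated (HCO2H, DCC, DMAP) to methyl 2-[(3S,4S,6R)-6-[(2E,4S,6S,7E)-4-(formyloxy)-2,6-dimethyl-8-phenylocta-2,7-dien-1-yl]-4,6-dimethyl-1,2-dioxan-3-yl]acetate F5. With Pd(OAc)2 and PBu3 in THF, zerovalent palladium would ionise the formate with inversion, CO2 would be lost, and hydride would pass from palladium to the more substituted allyl terminus C8 on the face opposite to the departed oxygen. That is the same stereochemical sense as the diazene shift. The fallback comes back to the route at 31.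

**Further compounds**
F1 | step 6 | (4S,5S)-4-[(2-methoxypropan-2-yl)peroxy]-1,5-dimethylcyclohex-1-ene | CC1=CC[C@H](OOC(C)(C)OC)[C@@H](C)C1
F2 | step 6 | (3S,4S)-3-[(2-methoxypropan-2-yl)peroxy]-4-methyl-6-oxoheptanal | O=CC[C@H](OOC(C)(C)OC)[C@@H](C)CC(C)=O
F3 | step 14 | (6S,7E)-6-methyl-8-phenyl-2-[(trimethylsilyl)methyl]octa-1,7-dien-4-one | C=C(C[Si](C)(C)C)CC(=O)C[C@H](C)/C=C/c1ccccc1
F4 | step 14 | methyl 2-[(3S,4S,6R)-4,6-dimethyl-6-[(6S,7E)-6-methyl-2-methylidene-4-oxo-8-phenyloct-7-en-1-yl]-1,2-dioxan-3-yl]acetate | C[C@H](/C=C/c1ccccc1)CC(=O)CC(=C)C[C@@]1(C)C[C@H](C)[C@H](CC(=O)OC)OO1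
F5 | step 16 | methyl 2-[(3S,4S,6R)-6-[(2E,4S,6S,7E)-4-(formyloxy)-2,6-dimethyl-8-phenylocta-2,7-dien-1-yl]-4,6-dimethyl-1,2-dioxan-3-yl]acetate | C[C@H](/C=C/c1ccccc1)C[C@H](OC=O)/C=C(\C)C[C@@]1(C)C[C@H](C)[C@H](CC(=O)OC)OO1
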